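**Retrosynthetic overview**
1. Target ⇐ peracid epoxidation of the 1(10)-alkene (last step) ⇐ 15-oxo enal by selective oxidation of the C15 allylic alcohol ⇐ 3S-alcohol by CBS reduction of a macrocyclic C3 enone.
2. Ten-membered carbocycle ⇐ intramolecular Nozaki–Hiyama–Kishi closure of C3–C4, a (Z)-alkenyl iodide adding to a C3 aldehyde.
3. Seco compound ⇐ Mitsunobu methacrylation with inversion at C8 ⇐ intermolecular Barbier-type carbonyl allylation forming C7–C8 between aldehyde 8 (C8–C10, C14, C1–C3) and bromomethyl butenolide 19 (C4–C7, C11–C13, C15).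
4. 19 ⇐ ring-closing metathesis of a 2-(bromomethyl)acrylate ⇐ (S,Z)-iodo dienol (directed hydroalumination–iodination; Sharpless kinetic resolution); 8 ⇐ Negishi carboalumination of a but-3-yn-1-ol ether plus oxirane.
5. Ring order: butenolide (metathesis) → α-methylene-γ-lactone (allylation) → ten-membered ring (Nozaki–Hiyama–Kishi) → oxirane.

Assumption: the SMILES is read, in germacrane numbering, as 1R,3S,6R,7R,8R,10R, with a trans-fused 12,6-lactone, a 1,10-epoxide derived from an E-alkene, and C3 and C6 cis on the 4,5-alkene. Positions are referred to by these numbers throughout.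

**Route**

Step 1
Reactants: 1 but-3-yn-1-ol
Product: 2 tert-butyl(but-3-yn-1-yloxy)dimethylsilane
Conditions: TBSCl, imidazole, CH2Cl2, 0 °C to rt
Reagents that add atoms: tert-butyldimethylsilyl chloride, CC(C)(C)[Si](C)(C)Cl
Why: Routine silylation of a primary alcohol protects the future C8 oxygen through the organoaluminium chemistry.

Step 2
Reactants: 2 tert-butyl(but-3-yn-1-yloxy)dimethylsilane; 3 oxirane
Product: 5 (E)-6-[(tert-butyldimethylsilyl)oxy]-4-methylhex-3-en-1-ol, via alkenyldimethylalane 4 (not isolated)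
Conditions: Me3Al, Cp2ZrCl2 (0.25 equiv), CH2Cl2, 0 °C to rt; then n-BuLi, THF, −78 °C; oxirane, −78 °C to rt; aq. Rochelle salt
Reagents that add atoms: trimethylaluminium, C[Al](C)C
Why: Negishi zirconium-catalysed carboalumination adds methyl and aluminium syn across the terminal alkyne, and the derived alanate opens oxirane with retention, so the E-trisubstituted C1(10) alkene is fixed here.

Step 3
Reactants: 5 (E)-6-[(tert-butyldimethylsilyl)oxy]-4-methylhex-3-en-1-ol
Product: 6 (E)-tert-butyl({6-[(4-methoxybenzyl)oxy]-3-methylhex-3-en-1-yl}oxy)dimethylsilane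
Conditions: NaH, PMBCl, Bu4NI (cat.), THF/DMF, 0 °C to rt
Reagents that add atoms: 4-methoxybenzyl chloride, COc1ccc(CCl)cc1
Why: Williamson etherification puts an oxidatively removable group on the future C3 oxygen, orthogonal to both silyl ethers used later.

Step 4
Reactants: 6 (E)-tert-butyl({6-[(4-methoxybenzyl)oxy]-3-methylhex-3-en-1-yl}oxy)dimethylsilane
Product: 7 (E)-6-[(4-methoxybenzyl)oxy]-3-methylhex-3-en-1-ol
Conditions: TBAF, THF, 0 °C to rt
Reagents that add atoms: none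
Why: Fluoride desilylation frees only the C8 hydroxyl because the PMB ether is inert to fluoride.

Step 5
Reactants: 7 (E)-6-[(4-methoxybenzyl)oxy]-3-methylhex-3-en-1-ol
Product: 8 (E)-6-[(4-methoxybenzyl)oxy]-3-methylhex-3-enal
Conditions: Dess–Martin periodinane, NaHCO3, CH2Cl2, 0 °C; used crude at once
Reagents that add atoms: none
Why: Buffered Dess–Martin oxidation gives the β,γ-unsaturated aldehyde without shifting the alkene into conjugation, provided it is used immediately.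

Step 6
Reactants: 9 prop-2-yn-1-ol
Product: 10 tert-butyldiphenyl(prop-2-yn-1-yloxy)silane
Conditions: TBDPSCl, imidazole, CH2Cl2, rt
Reagents that add atoms: tert-butyldiphenylsilyl chloride, CC(C)(C)[Si](Cl)(c1ccccc1)c1ccccc1
Why: Silylation installs a robust C15 oxygen protecting group that survives every step up to step 19.

Step 7
Reactants: 10 tert-butyldiphenyl(prop-2-yn-1-yloxy)silane; 11 (E)-but-2-enal
Product: 13 rac-(E)-1-[(tert-butyldiphenylsilyl)oxy]hept-5-en-2-yn-4-ol, via lithium acetylide 12 (not isolated)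
Conditions: n-BuLi, THF, −78 °C; then (E)-but-2-enal, −78 to 0 °C; H2O
Reagents that add atoms: none
Why: A lithium acetylide adds 1,2 to the enal to give the racemic alkenyl alkynyl carbinol (the future C6) in one operation.

Step 8
Reactants: 13 rac-(E)-1-[(tert-butyldiphenylsilyl)oxy]hept-5-en-2-yn-4-ol
Product: 14 (4S,5E)-1-[(tert-butyldiphenylsilyl)oxy]hept-5-en-2-yn-4-ol
Conditions: Ti(OiPr)4 (0.15 equiv), L-(+)-diisopropyl tartrate (0.2 equiv), t-BuOOH (0.6 equiv), 4 Å molecular sieves, CH2Cl2, −20 °C, to about 55% conversion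
Reagents that add atoms: none
Why: In this Sharpless kinetic resolution the L-(+)-tartrate catalyst epoxidises the 4R enantiomer of the secondary allylic alcohol much faster, so the 4S alcohol (the C6 configuration) is recovered in high ee.

Step 9
Reactants: 14 (4S,5E)-1-[(tert-butyldiphenylsilyl)oxy]hept-5-en-2-yn-4-ol
Product: 16 (2Z,4S,5E)-1-[(tert-butyldiphenylsilyl)oxy]-2-iodohepta-2,5-dien-4-ol, via cyclic alkenylaluminate 15 (not isolated)
Conditions: NaAlH2(OCH2CH2OMe)2, THF, 0 °C to rt; EtOAc; then I2, THF, −78 to 0 °C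
Reagents that add atoms: iodine, II
Why: Alkoxide-directed trans-hydroalumination delivers hydride to the alkyne carbon next to the carbinol, and iodinolysis with retention gives the (Z)-alkenyl iodide with iodine cis to C6, which is the 4,5-alkene geometry of the target.

Step 10
Reactants: 16 (2Z,4S,5E)-1-[(tert-butyldiphenylsilyl)oxy]-2-iodohepta-2,5-dien-4-ol; 17 2-(bromomethyl)acrylic acid
Product: 18 (2Z,4S,5E)-1-[(tert-butyldiphenylsilyl)oxy]-2-iodohepta-2,5-dien-4-yl 2-(bromomethyl)acrylate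
Conditions: DCC, DMAP (5 mol%), CH2Cl2, −20 to 0 °C
Reagents that add atoms: none
Why: Steglich esterification at low temperature acylates the secondary alcohol without touching the stereocentre or displacing the allylic bromide.

Step 11
Reactants: 18 (2Z,4S,5E)-1-[(tert-butyldiphenylsilyl)oxy]-2-iodohepta-2,5-dien-4-yl 2-(bromomethyl)acrylate
Product: 19 (S)-3-(bromomethyl)-5-{(Z)-3-[(tert-butyldiphenylsilyl)oxy]-2-iodoprop-1-en-1-yl}furan-2(5H)-one
Conditions: second-generation Grubbs catalyst RuCl2(=CHPh)(H2IMes)(PCy3) (5 mol%), CH2Cl2, 40 °C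
Reagents that add atoms: none
Why: Ring-closing metathesis between the propenyl group and the acrylate alkene forms the butenolide with loss of propene, while the trisubstituted iodoalkene is inert to the ruthenium carbene.

Step 12
Reactants: 19 (S)-3-(bromomethyl)-5-{(Z)-3-[(tert-butyldiphenylsilyl)oxy]-2-iodoprop-1-en-1-yl}furan-2(5H)-one; 8 (E)-6-[(4-methoxybenzyl)oxy]-3-methylhex-3-enal
Product: 21 (4R,5S)-4-{(1S,3E)-1-hydroxy-6-[(4-methoxybenzyl)oxy]-3-methylhex-3-en-1-yl}-5-{(Z)-3-[(tert-butyldiphenylsilyl)oxy]-2-iodoprop-1-en-1-yl}-3-methylideneoxolan-2-one, via allylzinc bromide 20 (not isolated)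
Conditions: Zn dust, THF/sat. aq. NH4Cl (2:1), 0 °C to rt
Reagents that add atoms: none
Why: In this Barbier-type carbonyl allylation the allylzinc attacks the aldehyde through its ring carbon C7 in a chair Zimmerman–Traxler transition state, anti to the C6 substituent (trans lactone) and with the aldehyde chain equatorial (7,8-anti, 8S), which unveils the α-methylene lactone and gives the C8 epimer that step 13 inverts.

Step 13
Reactants: 21 (4R,5S)-4-{(1S,3E)-1-hydroxy-6-[(4-methoxybenzyl)oxy]-3-methylhex-3-en-1-yl}-5-{(Z)-3-[(tert-butyldiphenylsilyl)oxy]-2-iodoprop-1-en-1-yl}-3-methylideneoxolan-2-one; 22 methacrylic acid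
Product: 23 (1R,3E)-1-[(2S,3R)-2-{(Z)-3-[(tert-butyldiphenylsilyl)oxy]-2-iodoprop-1-en-1-yl}-4-methylidene-5-oxooxolan-3-yl]-6-[(4-methoxybenzyl)oxy]-3-methylhex-3-en-1-yl methacrylate
Conditions: PPh3, DIAD, toluene, 0 °C to rt, BHT (trace), dark
Reagents that add atoms: none
Why: Mitsunobu esterification displaces the activated C8 oxygen by methacrylate with clean SN2 inversion, so the 8R (8β) ester configuration and the ester itself are installed together.

Step 14
Reactants: 23 (1R,3E)-1-[(2S,3R)-2-{(Z)-3-[(tert-butyldiphenylsilyl)oxy]-2-iodoprop-1-en-1-yl}-4-methylidene-5-oxooxolan-3-yl]-6-[(4-methoxybenzyl)oxy]-3-methylhex-3-en-1-yl methacrylate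
Product: 24 (1R,3E)-1-[(2S,3R)-2-{(Z)-3-[(tert-butyldiphenylsilyl)oxy]-2-iodoprop-1-en-1-yl}-4-methylidene-5-oxooxolan-3-yl]-6-hydroxy-3-methylhex-3-en-1-yl methacrylate
Conditions: DDQ, CH2Cl2/pH 7 buffer (10:1), 0 °C
Reagents that add atoms: none
Why: Oxidative cleavage of the PMB ether by DDQ is neutral and leaves the silyl ether, alkenyl iodide, methacrylate and methylene lactone untouched.

Step 15
Reactants: 24 (1R,3E)-1-[(2S,3R)-2-{(Z)-3-[(tert-butyldiphenylsilyl)oxy]-2-iodoprop-1-en-1-yl}-4-methylidene-5-oxooxolan-3-yl]-6-hydroxy-3-methylhex-3-en-1-yl methacrylate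
Product: 25 (1R,3E)-1-[(2S,3R)-2-{(Z)-3-[(tert-butyldiphenylsilyl)oxy]-2-iodoprop-1-en-1-yl}-4-methylidene-5-oxooxolan-3-yl]-3-methyl-6-oxohex-3-en-1-yl methacrylate
Conditions: Dess–Martin periodinane, NaHCO3, CH2Cl2, 0 °C; used crude at once
Reagents that add atoms: none
Why: Buffered Dess–Martin oxidation gives the C3 aldehyde under non-basic conditions that spare the β,γ-alkene and the Michael acceptors.

Step 16
Reactants: 25 (1R,3E)-1-[(2S,3R)-2-{(Z)-3-[(tert-butyldiphenylsilyl)oxy]-2-iodoprop-1-en-1-yl}-4-methylidene-5-oxooxolan-3-yl]-3-methyl-6-oxohex-3-en-1-yl methacrylate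
Product: 27 (6R,7R,8R)-15-[(tert-butyldiphenylsilyl)oxy]-3-hydroxy-8-(methacryloyloxy)germacra-1(10)E,4Z,11(13)-trien-12,6-olide (C3 epimer mixture), via alkenylchromium dichloride 26 (not isolated)
Conditions: CrCl2 (10 equiv), NiCl2 (0.1 equiv), DMSO/THF (3:1), rt, syringe-pump addition to 0.003 M
Reagents that add atoms: none
Why: In the intramolecular Nozaki–Hiyama–Kishi reaction the alkenyl iodide is converted, with retention of the Z geometry, into an alkenylchromium that adds only to the aldehyde, closing the ten-membered ring; the C3 epimer ratio does not matter because step 17 removes that centre.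

Step 17
Reactants: 27 (6R,7R,8R)-15-[(tert-butyldiphenylsilyl)oxy]-3-hydroxy-8-(methacryloyloxy)germacra-1(10)E,4Z,11(13)-trien-12,6-olide (C3 epimer mixture)
Product: 28 (6R,7R,8R)-15-[(tert-butyldiphenylsilyl)oxy]-8-(methacryloyloxy)-3-oxogermacra-1(10)E,4Z,11(13)-trien-12,6-olide
Conditions: Dess–Martin periodinane, NaHCO3, CH2Cl2, 0 °C
Reagents that add atoms: none
Why: Dess–Martin oxidation converges both allylic alcohol epimers on one enone under buffered conditions.

Step 18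
Reactants: 28 (6R,7R,8R)-15-[(tert-butyldiphenylsilyl)oxy]-8-(methacryloyloxy)-3-oxogermacra-1(10)E,4Z,11(13)-trien-12,6-olide
Product: 29 (3S,6R,7R,8R)-15-[(tert-butyldiphenylsilyl)oxy]-3-hydroxy-8-(methacryloyloxy)germacra-1(10)E,4Z,11(13)-trien-12,6-olide
Conditions: (R)-2-methyl-CBS-oxazaborolidine (1 equiv), catecholborane, toluene, −78 °C
Reagents that add atoms: none
Why: In the Corey–Bakshi–Shibata reduction the fully substituted alkenyl carbon C4 acts as the large group and the C2 methylene as the small one, so the (R)-catalyst delivers hydride 1,2 to give the 3S alcohol, and catecholborane at −78 °C leaves the ester-conjugated alkenes alone.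

Step 19
Reactants: 29 (3S,6R,7R,8R)-15-[(tert-butyldiphenylsilyl)oxy]-3-hydroxy-8-(methacryloyloxy)germacra-1(10)E,4Z,11(13)-trien-12,6-olide
Product: 30 (3S,6R,7R,8R)-3,15-dihydroxy-8-(methacryloyloxy)germacra-1(10)E,4Z,11(13)-trien-12,6-olide
Conditions: HF·pyridine, pyridine, THF, 0 °C to rt
Reagents that add atoms: none
Why: Pyridine-buffered HF removes the primary allylic silyl ether without base-induced Michael addition or acid-induced transannular cyclisation.

Step 20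
Reactants: 30 (3S,6R,7R,8R)-3,15-dihydroxy-8-(methacryloyloxy)germacra-1(10)E,4Z,11(13)-trien-12,6-olide
Product: 31 (3S,6R,7R,8R)-3-hydroxy-8-(methacryloyloxy)-15-oxogermacra-1(10)E,4E,11(13)-trien-12,6-olide
Conditions: TEMPO (0.2 equiv), PhI(OAc)2, CH2Cl2, rt
Reagents that add atoms: none
Why: The oxoammonium (TEMPO) oxidation is strongly selective for the primary allylic C15 alcohol over the secondary C3 alcohol and stops at the enal.

Step 21
Reactants: 31 (3S,6R,7R,8R)-3-hydroxy-8-(methacryloyloxy)-15-oxogermacra-1(10)E,4E,11(13)-trien-12,6-olide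
Product: 32 (1R,3S,6R,7R,8R,10R)-1,10-epoxy-3-hydroxy-8-(methacryloyloxy)-15-oxogermacra-4E,11(13)-dien-12,6-olide
Conditions: mCPBA (1.1 equiv), NaHCO3, CH2Cl2, 0 °C
Reagents that add atoms: 3-chloroperoxybenzoic acid, OOC(=O)c1cccc(Cl)c1
Why: Prilezhaev epoxidation picks the only electron-rich alkene (the other three are conjugated to carbonyls), and attack on the outer face of the E-1(10) alkene with C14 on the β face is expected to give the 1β,10α (1R,10R) oxirane.

**Compound list**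
1 | but-3-yn-1-ol | C#CCCO | starting material
2 | tert-butyl(but-3-yn-1-yloxy)dimethylsilane | C#CCCO[Si](C)(C)C(C)(C)C | intermediate
3 | oxirane | C1CO1 | starting material
4 | (E)-{4-[(tert-butyldimethylsilyl)oxy]-2-methylbut-1-en-1-yl}dimethylalane | C[Al](C)/C=C(\C)CCO[Si](C)(C)C(C)(C)C | intermediate (not isolated)
5 | (E)-6-[(tert-butyldimethylsilyl)oxy]-4-methylhex-3-en-1-ol | OCC/C=C(\C)CCO[Si](C)(C)C(C)(C)C | intermediate
6 | (E)-tert-butyl({6-[(4-methoxybenzyl)oxy]-3-methylhex-3-en-1-yl}oxy)dimethylsilane | COc1ccc(COCC/C=C(\C)CCO[Si](C)(C)C(C)(C)C)cc1 | intermediate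
7 | (E)-6-[(4-methoxybenzyl)oxy]-3-methylhex-3-en-1-ol | COc1ccc(COCC/C=C(\C)CCO)cc1 | intermediate
8 | (E)-6-[(4-methoxybenzyl)oxy]-3-methylhex-3-enal | COc1ccc(COCC/C=C(\C)CC=O)cc1 | intermediate
9 | prop-2-yn-1-ol | C#CCO | starting material
10 | tert-butyldiphenyl(prop-2-yn-1-yloxy)silane | C#CCO[Si](c1ccccc1)(c1ccccc1)C(C)(C)C | intermediate
11 | (E)-but-2-enal | C/C=C/C=O | starting material
12 | lithium 3-[(tert-butyldiphenylsilyl)oxy]prop-1-yn-1-ide | [Li]C#CCO[Si](c1ccccc1)(c1ccccc1)C(C)(C)C | intermediate (not isolated)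
13 | rac-(E)-1-[(tert-butyldiphenylsilyl)oxy]hept-5-en-2-yn-4-ol | C/C=C/C(O)C#CCO[Si](c1ccccc1)(c1ccccc1)C(C)(C)C | intermediate
14 | (4S,5E)-1-[(tert-butyldiphenylsilyl)oxy]hept-5-en-2-yn-4-ol | C/C=C/[C@H](O)C#CCO[Si](c1ccccc1)(c1ccccc1)C(C)(C)C | intermediate
15 | sodium cyclic alkenyl(alkoxy)bis(2-methoxyethoxy)aluminate from 14 (Al bonded to O4 and C2) | C/C=C/[C@@H]1O[Al-](OCCOC)(OCCOC)C(CO[Si](c2ccccc2)(c2ccccc2)C(C)(C)C)=C1.[Na+] | intermediate (not isolated)
16 | (2Z,4S,5E)-1-[(tert-butyldiphenylsilyl)oxy]-2-iodohepta-2,5-dien-4-ol | C/C=C/[C@H](O)/C=C(\I)CO[Si](c1ccccc1)(c1ccccc1)C(C)(C)C | intermediate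
17 | 2-(bromomethyl)acrylic acid | C=C(CBr)C(=O)O | starting material
18 | (2Z,4S,5E)-1-[(tert-butyldiphenylsilyl)oxy]-2-iodohepta-2,5-dien-4-yl 2-(bromomethyl)acrylate | C/C=C/[C@H](OC(=O)C(=C)CBr)/C=C(\I)CO[Si](c1ccccc1)(c1ccccc1)C(C)(C)C | intermediate
19 | (S)-3-(bromomethyl)-5-{(Z)-3-[(tert-butyldiphenylsilyl)oxy]-2-iodoprop-1-en-1-yl}furan-2(5H)-one | BrCC1=C[C@@H](/C=C(\I)CO[Si](c2ccccc2)(c2ccccc2)C(C)(C)C)OC1=O | intermediate
20 | {[(S)-5-{(Z)-3-[(tert-butyldiphenylsilyl)oxy]-2-iodoprop-1-en-1-yl}-2-oxo-2,5-dihydrofuran-3-yl]methyl}zinc bromide | Br[Zn]CC1=C[C@@H](/C=C(\I)CO[Si](c2ccccc2)(c2ccccc2)C(C)(C)C)OC1=O | intermediate (not isolated)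
21 | (4R,5S)-4-{(1S,3E)-1-hydroxy-6-[(4-methoxybenzyl)oxy]-3-methylhex-3-en-1-yl}-5-{(Z)-3-[(tert-butyldiphenylsilyl)oxy]-2-iodoprop-1-en-1-yl}-3-methylideneoxolan-2-one | C=C1C(=O)O[C@H](/C=C(\I)CO[Si](c2ccccc2)(c2ccccc2)C(C)(C)C)[C@H]1[C@@H](O)C/C(C)=C/CCOCc1ccc(OC)cc1 | intermediate
22 | methacrylic acid | C=C(C)C(=O)O | starting material
23 | (1R,3E)-1-[(2S,3R)-2-{(Z)-3-[(tert-butyldiphenylsilyl)oxy]-2-iodoprop-1-en-1-yl}-4-methylidene-5-oxooxolan-3-yl]-6-[(4-methoxybenzyl)oxy]-3-methylhex-3-en-1-yl methacrylate | C=C1C(=O)O[C@H](/C=C(\I)CO[Si](c2ccccc2)(c2ccccc2)C(C)(C)C)[C@H]1[C@H](OC(=O)C(C)=C)C/C(C)=C/CCOCc1ccc(OC)cc1 | intermediate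
24 | (1R,3E)-1-[(2S,3R)-2-{(Z)-3-[(tert-butyldiphenylsilyl)oxy]-2-iodoprop-1-en-1-yl}-4-methylidene-5-oxooxolan-3-yl]-6-hydroxy-3-methylhex-3-en-1-yl methacrylate | C=C1C(=O)O[C@H](/C=C(\I)CO[Si](c2ccccc2)(c2ccccc2)C(C)(C)C)[C@H]1[C@H](OC(=O)C(C)=C)C/C(C)=C/CCO | intermediate
25 | (1R,3E)-1-[(2S,3R)-2-{(Z)-3-[(tert-butyldiphenylsilyl)oxy]-2-iodoprop-1-en-1-yl}-4-methylidene-5-oxooxolan-3-yl]-3-methyl-6-oxohex-3-en-1-yl methacrylate | C=C1C(=O)O[C@H](/C=C(\I)CO[Si](c2ccccc2)(c2ccccc2)C(C)(C)C)[C@H]1[C@H](OC(=O)C(C)=C)C/C(C)=C/CC=O | intermediate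
26 | alkenylchromium dichloride from 25 (CrCl2 in place of iodine, trivalent chromium) | C=C1C(=O)O[C@H](/C=C(\[Cr](Cl)Cl)CO[Si](c2ccccc2)(c2ccccc2)C(C)(C)C)[C@H]1[C@H](OC(=O)C(C)=C)C/C(C)=C/CC=O | intermediate (not isolated)
27 | (6R,7R,8R)-15-[(tert-butyldiphenylsilyl)oxy]-3-hydroxy-8-(methacryloyloxy)germacra-1(10)E,4Z,11(13)-trien-12,6-olide, C3 epimer mixture | C=C(C)C(=O)O[C@@H]1C/C(C)=C/CC(O)/C(CO[Si](c3ccccc3)(c3ccccc3)C(C)(C)C)=C\[C@H]2OC(=O)C(=C)[C@@H]21 | intermediate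
28 | (6R,7R,8R)-15-[(tert-butyldiphenylsilyl)oxy]-8-(methacryloyloxy)-3-oxogermacra-1(10)E,4Z,11(13)-trien-12,6-olide | C=C(C)C(=O)O[C@@H]1C/C(C)=C/CC(=O)/C(CO[Si](c3ccccc3)(c3ccccc3)C(C)(C)C)=C\[C@H]2OC(=O)C(=C)[C@@H]21 | intermediate
29 | (3S,6R,7R,8R)-15-[(tert-butyldiphenylsilyl)oxy]-3-hydroxy-8-(methacryloyloxy)germacra-1(10)E,4Z,11(13)-trien-12,6-olide | C=C(C)C(=O)O[C@@H]1C/C(C)=C/C[C@H](O)/C(CO[Si](c3ccccc3)(c3ccccc3)C(C)(C)C)=C\[C@H]2OC(=O)C(=C)[C@@H]21 | intermediate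
30 | (3S,6R,7R,8R)-3,15-dihydroxy-8-(methacryloyloxy)germacra-1(10)E,4Z,11(13)-trien-12,6-olide | C=C(C)C(=O)O[C@@H]1C/C(C)=C/C[C@H](O)/C(CO)=C\[C@H]2OC(=O)C(=C)[C@@H]21 | intermediate
31 | (3S,6R,7R,8R)-3-hydroxy-8-(methacryloyloxy)-15-oxogermacra-1(10)E,4E,11(13)-trien-12,6-olide | C=C(C)C(=O)O[C@@H]1C/C(C)=C/C[C@H](O)/C(C=O)=C\[C@H]2OC(=O)C(=C)[C@@H]21 | intermediate
32 | (1R,3S,6R,7R,8R,10R)-1,10-epoxy-3-hydroxy-8-(methacryloyloxy)-15-oxogermacra-4E,11(13)-dien-12,6-olide | C=C(C)C(=O)O[C@@H]1C[C@@]2(C)O[C@@H]2C[C@H](O)/C(C=O)=C\[C@H]2OC(=O)C(=C)[C@@H]21 | target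

**Totals**
Total step count: 21. Longest linear sequence: 16 steps (steps 6–11, then 12–21, from prop-2-yn-1-ol).

**Three steps most likely to fail**

Step 13 (Mitsunobu inversion at the hindered C8 carbinol; elimination towards C9 or no reaction are the risks). The fallback sets out from bromide 19 and aldehyde 8 and comes back at 23. Bromide 19 is treated with Bu3SnCl and Zn in THF/aq. NH4Cl to give the allylstannane (S)-5-{(Z)-3-[(tert-butyldiphenylsilyl)oxy]-2-iodoprop-1-en-1-yl}-3-[(tributylstannyl)methyl]furan-2(5H)-one F1. BF3·OEt2-promoted addition of F1 to 8 in CH2Cl2 at −78 °C runs through an open, antiperiplanar transition state, which favours the 7,8-syn adduct, again anti to the C6 substituent. This gives the C8 epimer of 21, (4R,5S)-4-{(1R,3E)-1-hydroxy-6-[(4-methoxybenzyl)oxy]-3-methylhex-3-en-1-yl}-5-{(Z)-3-[(tert-butyldiphenylsilyl)oxy]-2-iodoprop-1-en-1-yl}-3-methylideneoxolan-2-one F2. Acylation of F2 with methacrylic anhydride, Et3N and DMAP, with retention, gives 23, so no inversion is needed.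

Step 16 (ten-membered ring closure; oligomerisation or isomerisation of the β,γ-unsaturated aldehyde are the risks). The fallback sets out from aldehyde 25 and comes back at enone 28, closing the same C3–C4 bond at the ketone oxidation level by a palladium-catalysed acyl–alkenyl coupling. Pinnick oxidation (NaClO2, NaH2PO4, 2-methyl-2-butene) gives (3E,6R)-6-[(2S,3R)-2-{(Z)-3-[(tert-butyldiphenylsilyl)oxy]-2-iodoprop-1-en-1-yl}-4-methylidene-5-oxooxolan-3-yl]-6-(methacryloyloxy)-4-methylhex-3-enoic acid F3. Hexamethylditin with Pd(PPh3)4 (zerovalent palladium) exchanges iodine for tin to give the corresponding trimethylstannyl acid F4. 1-Chloro-N,N,2-trimethylprop-1-en-1-amine converts F4 under neutral conditions into the stannyl acid chloride F5. Slow addition of F5 to Pd2(dba)3 and tri(2-furyl)phosphine in toluene effects an intramolecular acyl-Stille coupling that gives 28 directly; the route continues with step 18.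

Step 21 (face selectivity of the epoxidation rests on the ring conformation). The fallback sets out from enal 31 and comes back at 32, and delivers oxygen to the face opposite to the one a peracid attacks. NBS in THF/H2O at 0 °C forms the bromonium ion on the exposed face and water opens it at the tertiary C10, giving the bromohydrin (1S,3S,6R,7R,8R,10R)-1-bromo-3,10-dihydroxy-8-(methacryloyloxy)-15-oxogermacra-4E,11(13)-dien-12,6-olide F6. Ag2O in CH2Cl2 then closes the oxirane by displacement at C1 with inversion to give 32.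

**Further compounds**
F1 | step 13 | (S)-5-{(Z)-3-[(tert-butyldiphenylsilyl)oxy]-2-iodoprop-1-en-1-yl}-3-[(tributylstannyl)methyl]furan-2(5H)-one | CCCC[Sn](CCCC)(CCCC)CC1=C[C@@H](/C=C(\I)CO[Si](c2ccccc2)(c2ccccc2)C(C)(C)C)OC1=O
F2 | step 13 | (4R,5S)-4-{(1R,3E)-1-hydroxy-6-[(4-methoxybenzyl)oxy]-3-methylhex-3-en-1-yl}-5-{(Z)-3-[(tert-butyldiphenylsilyl)oxy]-2-iodoprop-1-en-1-yl}-3-methylideneoxolan-2-one | C=C1C(=O)O[C@H](/C=C(\I)CO[Si](c2ccccc2)(c2ccccc2)C(C)(C)C)[C@H]1[C@H](O)C/C(C)=C/CCOCc1ccc(OC)cc1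
F3 | step 16 | (3E,6R)-6-[(2S,3R)-2-{(Z)-3-[(tert-butyldiphenylsilyl)oxy]-2-iodoprop-1-en-1-yl}-4-methylidene-5-oxooxolan-3-yl]-6-(methacryloyloxy)-4-methylhex-3-enoic acid | C=C1C(=O)O[C@H](/C=C(\I)CO[Si](c2ccccc2)(c2ccccc2)C(C)(C)C)[C@H]1[C@H](OC(=O)C(C)=C)C/C(C)=C/CC(=O)O
F4 | step 16 | (3E,6R)-6-[(2S,3R)-2-{3-[(tert-butyldiphenylsilyl)oxy]-2-(trimethylstannyl)prop-1-en-1-yl}-4-methylidene-5-oxooxolan-3-yl]-6-(methacryloyloxy)-4-methylhex-3-enoic acid (tin cis to C6) | C=C1C(=O)O[C@H](/C=C(\[Sn](C)(C)C)CO[Si](c2ccccc2)(c2ccccc2)C(C)(C)C)[C@H]1[C@H](OC(=O)C(C)=C)C/C(C)=C/CC(=O)O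
F5 | step 16 | acid chloride of F4 | C=C1C(=O)O[C@H](/C=C(\[Sn](C)(C)C)CO[Si](c2ccccc2)(c2ccccc2)C(C)(C)C)[C@H]1[C@H](OC(=O)C(C)=C)C/C(C)=C/CC(=O)Cl
F6 | step 21 | (1S,3S,6R,7R,8R,10R)-1-bromo-3,10-dihydroxy-8-(methacryloyloxy)-15-oxogermacra-4E,11(13)-dien-12,6-olide | C=C(C)C(=O)O[C@@H]1C[C@@](C)(O)[C@@H](Br)C[C@H](O)/C(C=O)=C\[C@H]2OC(=O)C(=C)[C@@H]21
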